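**Plan**

- Cuts: the three interflavan bonds (C4–C6, C4–C8, C4–C6, top to bottom) are cut first, which reduces the tetramer to four copies of one protected (2R,3R)-flavan-3-ol, 12. In 12, ring C is cut at C2–C3, then at O1–C2 (ester) and C4a–C4 (allyl).
- Enabling feature: in ring C of every unit, O1 is a ring-A phenol oxygen and C2 carries ring B. O1–C2 can therefore be stored as an aryl 3,4-dioxybenzoate (C2 at the acid level) beside an allyl group on C4a (C4, C3), and C2=C3 becomes the double bond of a cyclic aryl enol ether, made by titanium-alkylidene carbonyl–olefin metathesis.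
- Forward: ring-A phenol → O-allyl → Claisen → aroyl ester → ring C closed at C2=C3 → hydroboration/oxidation → 3-ketone → cis-alcohol 12. Compound 12 is turned into four blocks and the chain is joined 1→2 (C4–C6), then 2→3 (C4–C8), then 3→4 (C4–C6).
- Stereochemistry: C2 and C3 of all four units come from one catalyst-controlled transfer hydrogenation with dynamic kinetic resolution of the racemic flavan-3-one (2,3-cis, 2R,3R). Each C4 comes from arene attack on the flavan-4-yl cation trans to the 3-acetoxy group (4β).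
- Helpers and their removal: the enol ether/ketone oxidation level at C2–C3 (adjusted in steps 5–7), bromine caps at C8 (and C6), a 4-arylthio latent leaving group, acetates and benzyl ethers (all gone after steps 16–19).

Key step: step 4

Assumption: the (R,R)-TsDPEN ligand is taken to deliver hydride to the ketone face that gives the (3R) carbinol; should a trial on 11 show the opposite sense, the (S,S) ligand is used and nothing else changes.

**Route**

Step 1
Reactants: 1 3,5-bis(benzyloxy)phenol; 2 allyl bromide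
Product: 3 1-(allyloxy)-3,5-bis(benzyloxy)benzene
Conditions: K2CO3, acetone, reflux
Reagents that add atoms: none
Why: Williamson ether synthesis at the only free phenol with a primary allylic bromide; no stereocentre is involved.

Step 2
Reactants: 3 1-(allyloxy)-3,5-bis(benzyloxy)benzene
Product: 4 2-allyl-3,5-bis(benzyloxy)phenol
Conditions: N,N-diethylaniline, 190 °C
Reagents that add atoms: none
Why: aromatic Claisen rearrangement ([3,3]) delivers the allyl group from the oxygen that becomes O1 to one of the two equivalent free ortho carbons (the future C4a), so C4 and C3 arrive with the correct regiochemistry and the phenol is set free again.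

Step 3
Reactants: 4 2-allyl-3,5-bis(benzyloxy)phenol; 5 3,4-bis(benzyloxy)benzoic acid
Product: 6 2-allyl-3,5-bis(benzyloxy)phenyl 3,4-bis(benzyloxy)benzoate
Conditions: DCC, DMAP (cat.), CH2Cl2, rt
Reagents that add atoms: none
Why: Steglich esterification attaches ring B and the future C2 (as the ester carbonyl) to O1 and places the carbonyl within reach of the allyl terminus.

Step 4
Reactants: 6 2-allyl-3,5-bis(benzyloxy)phenyl 3,4-bis(benzyloxy)benzoate
Product: 8 5,7-bis(benzyloxy)-2-[3,4-bis(benzyloxy)phenyl]-4H-chromene, via titanium alkylidene 7 (not isolated)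
Conditions: TiCl4, TMEDA, Zn, PbCl2 (cat.), CH3CHBr2, THF–CH2Cl2, 0 → 65 °C
Reagents that add atoms: none
Why: The reduced titanium ethylidene generated from TiCl4, Zn and CH3CHBr2 first undergoes [2+2] cycloaddition/cycloreversion with the monosubstituted alkene of the allyl group (propene leaves) to give the substrate-bound alkylidene 7, whose nucleophilic carbon (the future C3) adds across the C=O of the ortho aryl ester (the future C2) to an oxatitanacyclobutane that cycloreverts to the enol ether, the strong Ti=O bond being the driving force. The closest known reaction type is the olefinic-ester cyclization with Takai–Utimoto titanium alkylidenes (carbonyl–olefin metathesis), which converts alkenyl esters into six- and seven-membered cyclic enol ethers. Ring C (O1, C2, C3, C4, C4a, C8a) is closed by the C2=C3 bond in a 6-exo sense with respect to the ester C=O, the four-membered metallacycle being spiro to the new ring at C2. No stereocentre is created: C2 and C3 are deliberately left sp2 and receive their configuration in step 7. The step needs chemoselectivity (alkylidene exchange at the alkene before direct ethylidenation of the ester) and positional integrity of the double bond; the terminal allyl group is the only alkene and sits within reach of the only carbonyl group, the benzyl ethers are inert to the reagent, and the non-acidic medium keeps the 4H-chromene from isomerising to the conjugated 2H-chromene.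

Step 5
Reactants: 8 5,7-bis(benzyloxy)-2-[3,4-bis(benzyloxy)phenyl]-4H-chromene
Product: 10 rac-(2,3-trans)-5,7-bis(benzyloxy)-2-[3,4-bis(benzyloxy)phenyl]chroman-3-ol, via 3-boryl flavan 9 (not isolated)
Conditions: BH3·THF, THF, 0 °C → rt; then NaOH (aq), H2O2, 0 °C
Reagents that add atoms: borane–tetrahydrofuran, B.C1CCOC1 (boron of 9); hydrogen peroxide, OO (oxygen at C3 of 10)
Why: Brown hydroboration–oxidation of the enol ether places boron at C3 (β to O1 and remote from the aryl group) by syn addition, and oxidation with retention should give the 2,3-trans alcohol as a racemate; its configuration is erased in step 6.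

Step 6
Reactants: 10 rac-(2,3-trans)-5,7-bis(benzyloxy)-2-[3,4-bis(benzyloxy)phenyl]chroman-3-ol
Product: 11 rac-5,7-bis(benzyloxy)-2-[3,4-bis(benzyloxy)phenyl]chroman-3-one
Conditions: Dess–Martin periodinane, NaHCO3, CH2Cl2, rt
Reagents that add atoms: none
Why: Dess–Martin oxidation of the secondary alcohol under buffered, non-epimerising conditions gives the flavan-3-one, a reaction type established on tetra-O-benzyl flavan-3-ols.

Step 7
Reactants: 11 rac-5,7-bis(benzyloxy)-2-[3,4-bis(benzyloxy)phenyl]chroman-3-one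
Product: 12 5,7,3′,4′-tetra-O-benzyl-(−)-epicatechin, (2R,3R)
Conditions: RuCl[(R,R)-TsDPEN](p-cymene) (2 mol %), HCO2H–Et3N (5:2), CH2Cl2, 30 °C
Reagents that add atoms: none
Why: Noyori asymmetric transfer hydrogenation with dynamic kinetic resolution: the α-aryl-α-aryloxy ketone racemises at C2 through its enol under the amine buffer while the chiral Ru–H reduces only the matched enantiomer, hydride arriving anti to the C2 aryl group, so C3 (R) and C2 (R) should be set together as the 2,3-cis alcohol, as with other α-aryl cyclic ketones.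

Step 8
Reactants: 12 5,7,3′,4′-tetra-O-benzyl-(−)-epicatechin
Product: 13 8-bromo-5,7,3′,4′-tetra-O-benzyl-(−)-epicatechin
Conditions: NBS (1.0 equiv), CH2Cl2, −78 → −40 °C
Reagents that add atoms: N-bromosuccinimide, O=C1CCC(=O)N1Br
Why: electrophilic aromatic bromination takes place at C8, the most nucleophilic ring-A carbon (between O1 and the 7-benzyloxy group), and caps it for the later C6-selective coupling.

Step 9
Reactants: 13 8-bromo-5,7,3′,4′-tetra-O-benzyl-(−)-epicatechin
Product: 14 3-O-acetyl-8-bromo-5,7,3′,4′-tetra-O-benzyl-(−)-epicatechin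
Conditions: Ac2O, pyridine, DMAP (cat.), rt
Reagents that add atoms: acetic anhydride, CC(=O)OC(C)=O
Why: standard acylation masks the C3 hydroxyl so that it cannot compete as an O-nucleophile with the weakly nucleophilic C6 in step 17.

Step 10
Reactants: 12 5,7,3′,4′-tetra-O-benzyl-(−)-epicatechin
Product: 15 4β-(2-ethoxyethoxy)-5,7,3′,4′-tetra-O-benzyl-(−)-epicatechin
Conditions: DDQ (2 equiv), 2-ethoxyethanol, CH2Cl2, rt
Reagents that add atoms: 2-ethoxyethanol, CCOCCO
Why: DDQ benzylic oxidation: hydride abstraction from C4 (activated by the ortho and para oxygens of ring A) gives a quinone-methide-type cation that the alcohol should capture trans to the C3 hydroxyl (4β), as established for benzylated flavan-3-ols.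

Step 11
Reactants: 15 4β-(2-ethoxyethoxy)-5,7,3′,4′-tetra-O-benzyl-(−)-epicatechin
Product: 16 3-O-acetyl-4β-(2-ethoxyethoxy)-5,7,3′,4′-tetra-O-benzyl-(−)-epicatechin
Conditions: Ac2O, pyridine, DMAP (cat.), rt
Reagents that add atoms: acetic anhydride, CC(=O)OC(C)=O
Why: acylation under basic conditions leaves the acid-labile C4 ether untouched and installs the C3 acetate that later shields the α-face of the C4 cation.

Step 12
Reactants: 16 3-O-acetyl-4β-(2-ethoxyethoxy)-5,7,3′,4′-tetra-O-benzyl-(−)-epicatechin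
Product: 17 3-O-acetyl-6,8-dibromo-4β-(2-ethoxyethoxy)-5,7,3′,4′-tetra-O-benzyl-(−)-epicatechin
Conditions: NBS (2.2 equiv), CH2Cl2, −20 → 0 °C
Reagents that add atoms: N-bromosuccinimide, O=C1CCC(=O)N1Br
Why: twofold electrophilic aromatic bromination fills both free ring-A carbons (C8, then C6), so this electrophile has no nucleophilic site and cannot self-condense.

Step 13
Reactants: 16 3-O-acetyl-4β-(2-ethoxyethoxy)-5,7,3′,4′-tetra-O-benzyl-(−)-epicatechin
Product: 18 3-O-acetyl-8-bromo-4β-(2-ethoxyethoxy)-5,7,3′,4′-tetra-O-benzyl-(−)-epicatechin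
Conditions: NBS (1.0 equiv), CH2Cl2, −78 → −40 °C
Reagents that add atoms: N-bromosuccinimide, O=C1CCC(=O)N1Br
Why: electrophilic aromatic monobromination at C8 (the more reactive ring-A carbon, remote from the C4 substituent) leaves C6 as the only open nucleophilic position.

Step 14
Reactants: 18 3-O-acetyl-8-bromo-4β-(2-ethoxyethoxy)-5,7,3′,4′-tetra-O-benzyl-(−)-epicatechin
Product: 19 3-O-acetyl-8-bromo-4β-(2,6-dimethylphenylthio)-5,7,3′,4′-tetra-O-benzyl-(−)-epicatechin
Conditions: 2,6-dimethylbenzenethiol (3 equiv), BF3·OEt2 (cat.), CH2Cl2, −78 → −30 °C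
Reagents that add atoms: 2,6-dimethylbenzenethiol, Cc1cccc(C)c1S
Why: Lewis-acid SN1 exchange at C4 (ionisation of the benzylic ether, capture by the thiol trans to the 3-acetoxy group) gives a thioether that is inert to hard Lewis acids and serves as the latent leaving group of unit 2.

Step 15
Reactants: 17 3-O-acetyl-6,8-dibromo-4β-(2-ethoxyethoxy)-5,7,3′,4′-tetra-O-benzyl-(−)-epicatechin; 19 3-O-acetyl-8-bromo-4β-(2,6-dimethylphenylthio)-5,7,3′,4′-tetra-O-benzyl-(−)-epicatechin
Product: 20 protected dimer, unit 1-(4β→6)-unit 2, with Br at C6 and C8 of unit 1, Br at C8 and the 4β-arylthio group on unit 2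
Conditions: BF3·OEt2 (cat.), 19 (2 equiv), 4 Å molecular sieves, CH2Cl2, −78 → −40 °C
Reagents that add atoms: none
Why: Friedel–Crafts alkylation by the flavan-4-yl cation of 17: bromine at C8 of 19 leaves C6 as the only ring-A nucleophile (4→6 regiochemistry), the 3-acetoxy group directs the arene to the β-face (3,4-trans), and the thioether does not ionise under the hard Lewis acid.

Step 16
Reactants: 20 protected dimer; 16 3-O-acetyl-4β-(2-ethoxyethoxy)-5,7,3′,4′-tetra-O-benzyl-(−)-epicatechin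
Product: 21 protected trimer, unit 1-(4β→6)-unit 2-(4β→8)-unit 3, with the 4β-(2-ethoxyethoxy) group on unit 3
Conditions: AgOSO2CF3 (AgOTf, 1.5 equiv), 2,6-di-tert-butyl-4-methylpyridine, 16 (2 equiv), 4 Å molecular sieves, CH2Cl2, −40 → 0 °C
Reagents that add atoms: none
Why: orthogonal thiophilic activation: the silver salt ionises only the C4–S bond of unit 2, the cation is taken by the most nucleophilic carbon of 16 (C8) trans to the 3-acetoxy group, and the buffered, soft conditions leave the C4 ether of 16 in place for the next coupling.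

Step 17
Reactants: 21 protected trimer; 14 3-O-acetyl-8-bromo-5,7,3′,4′-tetra-O-benzyl-(−)-epicatechin
Product: 22 protected tetramer (16 benzyl ethers, 4 acetates, 4 aryl bromides)
Conditions: BF3·OEt2 (cat.), 14 (3 equiv), 4 Å molecular sieves, CH2Cl2, −78 → −40 °C
Reagents that add atoms: none
Why: Friedel–Crafts alkylation by the C4 cation of unit 3: the excess of 14, with C8 capped by bromine, offers only C6 (4→6), and the 3-acetoxy group again secures 4β attack; the sole competing ring-A carbon on the trimer is the crowded C6 of unit 3.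

Step 18
Reactants: 22 protected tetramer
Product: 23 hexadeca-O-benzyl tetrabromo tetramer with four free C3 hydroxyls
Conditions: K2CO3 (cat.), MeOH–THF, 40 °C
Reagents that add atoms: none
Why: base-catalysed transesterification (Zemplén type) removes the four acetates without touching benzyl ethers, aryl bromides or the interflavan bonds.

Step 19
Reactants: 23 hexadeca-O-benzyl tetrabromo tetramer
Product: 24 epicatechin-(4β→6)-epicatechin-(4β→8)-epicatechin-(4β→6)-epicatechin (CNP0120618.1)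
Conditions: H2 (1 atm), Pd(OH)2/C, Et3N, THF–MeOH–H2O, rt
Reagents that add atoms: none
Why: catalytic hydrogenolysis cleaves all sixteen benzyl ethers and, with the amine as acid scavenger, hydrodehalogenates the four aryl bromides in the same operation; no stereocentre is affected.

**Compound list**

1 | 3,5-bis(benzyloxy)phenol | Oc1cc(OCc2ccccc2)cc(OCc2ccccc2)c1 | starting material
2 | allyl bromide | C=CCBr | starting material
3 | 1-(allyloxy)-3,5-bis(benzyloxy)benzene | C=CCOc1cc(OCc2ccccc2)cc(OCc2ccccc2)c1 | intermediate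
4 | 2-allyl-3,5-bis(benzyloxy)phenol | Oc1cc(OCc2ccccc2)cc(OCc2ccccc2)c1CC=C | intermediate
5 | 3,4-bis(benzyloxy)benzoic acid | OC(=O)c1ccc(OCc2ccccc2)c(OCc2ccccc2)c1 | starting material
6 | 2-allyl-3,5-bis(benzyloxy)phenyl 3,4-bis(benzyloxy)benzoate | C=CCc1c(OC(=O)c2ccc(OCc3ccccc3)c(OCc3ccccc3)c2)cc(OCc2ccccc2)cc1OCc1ccccc1 | intermediate
7 | titanium alkylidene of 6 (dichlorotitanium alkylidene at the former allyl CH; TMEDA ligands omitted) | Cl[Ti](Cl)=CCc1c(OC(=O)c2ccc(OCc3ccccc3)c(OCc3ccccc3)c2)cc(OCc2ccccc2)cc1OCc1ccccc1 | intermediate (not isolated)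
8 | 5,7-bis(benzyloxy)-2-[3,4-bis(benzyloxy)phenyl]-4H-chromene | C1C=C(c2ccc(OCc3ccccc3)c(OCc3ccccc3)c2)Oc2cc(OCc3ccccc3)cc(OCc3ccccc3)c12 | intermediate
9 | rac-(2,3-trans)-3-boryl-5,7-bis(benzyloxy)-2-[3,4-bis(benzyloxy)phenyl]chroman (racemate, one enantiomer drawn) | B[C@H]1Cc2c(OCc3ccccc3)cc(OCc3ccccc3)cc2O[C@@H]1c1ccc(OCc2ccccc2)c(OCc2ccccc2)c1 | intermediate (not isolated)
10 | rac-(2,3-trans)-5,7-bis(benzyloxy)-2-[3,4-bis(benzyloxy)phenyl]chroman-3-ol (racemate, one enantiomer drawn) | O[C@H]1Cc2c(OCc3ccccc3)cc(OCc3ccccc3)cc2O[C@@H]1c1ccc(OCc2ccccc2)c(OCc2ccccc2)c1 | intermediate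
11 | rac-5,7-bis(benzyloxy)-2-[3,4-bis(benzyloxy)phenyl]chroman-3-one | O=C1Cc2c(OCc3ccccc3)cc(OCc3ccccc3)cc2OC1c1ccc(OCc2ccccc2)c(OCc2ccccc2)c1 | intermediate
12 | 5,7,3′,4′-tetra-O-benzyl-(−)-epicatechin, (2R,3R) | O[C@@H]1Cc2c(OCc3ccccc3)cc(OCc3ccccc3)cc2O[C@@H]1c1ccc(OCc2ccccc2)c(OCc2ccccc2)c1 | intermediate
13 | 8-bromo-5,7,3′,4′-tetra-O-benzyl-(−)-epicatechin | O[C@@H]1Cc2c(OCc3ccccc3)cc(OCc3ccccc3)c(Br)c2O[C@@H]1c1ccc(OCc2ccccc2)c(OCc2ccccc2)c1 | intermediate
14 | 3-O-acetyl-8-bromo-5,7,3′,4′-tetra-O-benzyl-(−)-epicatechin | CC(=O)O[C@@H]1Cc2c(OCc3ccccc3)cc(OCc3ccccc3)c(Br)c2O[C@@H]1c1ccc(OCc2ccccc2)c(OCc2ccccc2)c1 | intermediate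
15 | 4β-(2-ethoxyethoxy)-5,7,3′,4′-tetra-O-benzyl-(−)-epicatechin (2,3-cis, 3,4-trans) | c9ccccc9COc1cc(OCc9ccccc9)c2c(c1)O[C@H](c8ccc(OCc9ccccc9)c(OCc9ccccc9)c8)[C@H](O)[C@H]2OCCOCC | intermediate
16 | 3-O-acetyl-4β-(2-ethoxyethoxy)-5,7,3′,4′-tetra-O-benzyl-(−)-epicatechin | c9ccccc9COc1cc(OCc9ccccc9)c2c(c1)O[C@H](c8ccc(OCc9ccccc9)c(OCc9ccccc9)c8)[C@H](OC(C)=O)[C@H]2OCCOCC | intermediate
17 | 3-O-acetyl-6,8-dibromo-4β-(2-ethoxyethoxy)-5,7,3′,4′-tetra-O-benzyl-(−)-epicatechin | c9ccccc9COc1c(Br)c(OCc9ccccc9)c2c(c1Br)O[C@H](c8ccc(OCc9ccccc9)c(OCc9ccccc9)c8)[C@H](OC(C)=O)[C@H]2OCCOCC | intermediate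
18 | 3-O-acetyl-8-bromo-4β-(2-ethoxyethoxy)-5,7,3′,4′-tetra-O-benzyl-(−)-epicatechin | c9ccccc9COc1cc(OCc9ccccc9)c2c(c1Br)O[C@H](c8ccc(OCc9ccccc9)c(OCc9ccccc9)c8)[C@H](OC(C)=O)[C@H]2OCCOCC | intermediate
19 | 3-O-acetyl-8-bromo-4β-(2,6-dimethylphenylthio)-5,7,3′,4′-tetra-O-benzyl-(−)-epicatechin | c9ccccc9COc1cc(OCc9ccccc9)c2c(c1Br)O[C@H](c8ccc(OCc9ccccc9)c(OCc9ccccc9)c8)[C@H](OC(C)=O)[C@H]2Sc1c(C)cccc1C | intermediate
20 | protected dimer: [3-O-acetyl-6,8-dibromo-tetra-O-benzylepicatechin]-(4β→6)-[3-O-acetyl-8-bromo-4β-(2,6-dimethylphenylthio)-tetra-O-benzylepicatechin] | c9ccccc9COc1c(Br)c(OCc9ccccc9)c2c(c1Br)O[C@H](c8ccc(OCc9ccccc9)c(OCc9ccccc9)c8)[C@H](OC(C)=O)[C@H]2c1c(OCc9ccccc9)c(Br)c2c(c1OCc9ccccc9)[C@H](Sc7c(C)cccc7C)[C@@H](OC(C)=O)[C@@H](c8ccc(OCc9ccccc9)c(OCc9ccccc9)c8)O2 | intermediate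
21 | protected trimer: dimer as in 20, joined (4β→8) to 3-O-acetyl-4β-(2-ethoxyethoxy)-tetra-O-benzylepicatechin | c9ccccc9COc1c(Br)c(OCc9ccccc9)c2c(c1Br)O[C@H](c8ccc(OCc9ccccc9)c(OCc9ccccc9)c8)[C@H](OC(C)=O)[C@H]2c1c(OCc9ccccc9)c(Br)c2c(c1OCc9ccccc9)[C@H](c1c(OCc9ccccc9)cc(OCc9ccccc9)c3c1O[C@H](c8ccc(OCc9ccccc9)c(OCc9ccccc9)c8)[C@H](OC(C)=O)[C@H]3OCCOCC)[C@@H](OC(C)=O)[C@@H](c8ccc(OCc9ccccc9)c(OCc9ccccc9)c8)O2 | intermediate
22 | protected tetramer: trimer as in 21, joined (4β→6) to 3-O-acetyl-8-bromo-tetra-O-benzylepicatechin | c9ccccc9COc1c(Br)c(OCc9ccccc9)c2c(c1Br)O[C@H](c8ccc(OCc9ccccc9)c(OCc9ccccc9)c8)[C@H](OC(C)=O)[C@H]2c1c(OCc9ccccc9)c(Br)c2c(c1OCc9ccccc9)[C@H](c1c(OCc9ccccc9)cc(OCc9ccccc9)c3c1O[C@H](c8ccc(OCc9ccccc9)c(OCc9ccccc9)c8)[C@H](OC(C)=O)[C@H]3c1c(OCc9ccccc9)c(Br)c3c(c1OCc9ccccc9)C[C@@H](OC(C)=O)[C@@H](c8ccc(OCc9ccccc9)c(OCc9ccccc9)c8)O3)[C@@H](OC(C)=O)[C@@H](c8ccc(OCc9ccccc9)c(OCc9ccccc9)c8)O2 | intermediate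
23 | hexadeca-O-benzyl tetrabromo tetramer, four free C3 hydroxyls | c9ccccc9COc1c(Br)c(OCc9ccccc9)c2c(c1Br)O[C@H](c8ccc(OCc9ccccc9)c(OCc9ccccc9)c8)[C@H](O)[C@H]2c1c(OCc9ccccc9)c(Br)c2c(c1OCc9ccccc9)[C@H](c1c(OCc9ccccc9)cc(OCc9ccccc9)c3c1O[C@H](c8ccc(OCc9ccccc9)c(OCc9ccccc9)c8)[C@H](O)[C@H]3c1c(OCc9ccccc9)c(Br)c3c(c1OCc9ccccc9)C[C@@H](O)[C@@H](c8ccc(OCc9ccccc9)c(OCc9ccccc9)c8)O3)[C@@H](O)[C@@H](c8ccc(OCc9ccccc9)c(OCc9ccccc9)c8)O2 | intermediate
24 | epicatechin-(4β→6)-epicatechin-(4β→8)-epicatechin-(4β→6)-epicatechin | Oc1cc(O)c2c(c1)O[C@H](c1ccc(O)c(O)c1)[C@H](O)[C@H]2c1c(O)cc2c(c1O)[C@H](c1c(O)cc(O)c3c1O[C@H](c1ccc(O)c(O)c1)[C@H](O)[C@H]3c1c(O)cc3c(c1O)C[C@@H](O)[C@@H](c1ccc(O)c(O)c1)O3)[C@@H](O)[C@@H](c1ccc(O)c(O)c1)O2 | target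

**Step count**

Total steps: 19. Longest linear sequence: 16 steps (1–7, 10, 11, 13–19).

**Steps most likely to fail, with fallbacks**

Step 4. The titanium ethylidene may olefinate the ester carbonyl directly before it exchanges with the allyl group, or the allyl double bond may migrate into conjugation with ring A. The fallback splits the closure into two operations and sets out from ester 6. Methylenation of the ester carbonyl with Cp2TiMe2 (toluene, 70 °C) should give the diene 2-allyl-3,5-bis(benzyloxy)phenyl 1-[3,4-bis(benzyloxy)phenyl]vinyl ether F1. Ring-closing olefin metathesis of F1 with the second-generation Grubbs catalyst, RuCl2(=CHPh)(H2IMes)(PCy3) (toluene, 70 °C), then closes C2=C3 with loss of ethene and comes back to the route at chromene 8.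

Step 7. Racemisation at C2 may be slow relative to reduction, or the catalyst may discriminate the two ketone faces poorly, so that cis/trans or enantiomer mixtures result. The fallback sets C2 by a chiral reagent and sets out from chromene 8. Hydroboration with monoisopinocampheylborane (IpcBH2 prepared from (+)-α-pinene, or its antipode if the sense proves opposite) followed by NaOH/H2O2 should give (2R,3S)-5,7,3′,4′-tetra-O-benzylcatechin F2. Dess–Martin oxidation converts it into (2R)-5,7-bis(benzyloxy)-2-[3,4-bis(benzyloxy)phenyl]chroman-3-one F3 without touching C2. Reduction with LiBH(s-Bu)3 (THF, −78 °C) delivers hydride by equatorial attack to give the axial, 2,3-cis alcohol and comes back to the route at 12.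

Step 15. The C6 carbon of the bromine-capped, thio-substituted nucleophile 19 may be too hindered and electron-poor to capture the cation before it eliminates or is recaptured by the liberated alcohol. The fallback drops the pre-installed thioether and installs each leaving group after the coupling by C–H oxidation; it sets out from 17 and 14.

- BF3·OEt2-mediated coupling of 17 with the less hindered 14 should give the protected dimer with an unsubstituted C4 in unit 2, F4.
- DDQ with 2-ethoxyethanol oxidises its only benzylic CH2 to the dimer carrying a 4β-(2-ethoxyethoxy) group on unit 2, F5.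
- Acetylation of 12 (Ac2O, pyridine) gives 3-O-acetyl-5,7,3′,4′-tetra-O-benzyl-(−)-epicatechin F6.
- BF3·OEt2-mediated coupling of F5 with F6 at its C8 gives the protected trimer with an unsubstituted C4 in unit 3, F7.
- A second DDQ/2-ethoxyethanol oxidation comes back to the route at trimer 21.

**Further compounds**

F1 | step 4 | 2-allyl-3,5-bis(benzyloxy)phenyl 1-[3,4-bis(benzyloxy)phenyl]vinyl ether | C=CCc1c(OC(=C)c2ccc(OCc3ccccc3)c(OCc3ccccc3)c2)cc(OCc2ccccc2)cc1OCc1ccccc1
F2 | step 7 | (2R,3S)-5,7,3′,4′-tetra-O-benzylcatechin | O[C@H]1Cc2c(OCc3ccccc3)cc(OCc3ccccc3)cc2O[C@@H]1c1ccc(OCc2ccccc2)c(OCc2ccccc2)c1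
F3 | step 7 | (2R)-5,7-bis(benzyloxy)-2-[3,4-bis(benzyloxy)phenyl]chroman-3-one | O=C1Cc2c(OCc3ccccc3)cc(OCc3ccccc3)cc2O[C@@H]1c1ccc(OCc2ccccc2)c(OCc2ccccc2)c1
F4 | step 15 | protected dimer: [3-O-acetyl-6,8-dibromo-tetra-O-benzylepicatechin]-(4β→6)-[3-O-acetyl-8-bromo-tetra-O-benzylepicatechin] | c9ccccc9COc1c(Br)c(OCc9ccccc9)c2c(c1Br)O[C@H](c8ccc(OCc9ccccc9)c(OCc9ccccc9)c8)[C@H](OC(C)=O)[C@H]2c1c(OCc9ccccc9)c(Br)c2c(c1OCc9ccccc9)C[C@@H](OC(C)=O)[C@@H](c8ccc(OCc9ccccc9)c(OCc9ccccc9)c8)O2
F5 | step 15 | protected dimer as F4 with a 4β-(2-ethoxyethoxy) group on unit 2 | c9ccccc9COc1c(Br)c(OCc9ccccc9)c2c(c1Br)O[C@H](c8ccc(OCc9ccccc9)c(OCc9ccccc9)c8)[C@H](OC(C)=O)[C@H]2c1c(OCc9ccccc9)c(Br)c2c(c1OCc9ccccc9)[C@H](OCCOCC)[C@@H](OC(C)=O)[C@@H](c8ccc(OCc9ccccc9)c(OCc9ccccc9)c8)O2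
F6 | step 15 | 3-O-acetyl-5,7,3′,4′-tetra-O-benzyl-(−)-epicatechin | CC(=O)O[C@@H]1Cc2c(OCc3ccccc3)cc(OCc3ccccc3)cc2O[C@@H]1c1ccc(OCc2ccccc2)c(OCc2ccccc2)c1
F7 | step 15 | protected trimer as 21 with an unsubstituted C4 (CH2) in unit 3 | c9ccccc9COc1c(Br)c(OCc9ccccc9)c2c(c1Br)O[C@H](c8ccc(OCc9ccccc9)c(OCc9ccccc9)c8)[C@H](OC(C)=O)[C@H]2c1c(OCc9ccccc9)c(Br)c2c(c1OCc9ccccc9)[C@H](c1c(OCc9ccccc9)cc(OCc9ccccc9)c3c1O[C@H](c8ccc(OCc9ccccc9)c(OCc9ccccc9)c8)[C@H](OC(C)=O)C3)[C@@H](OC(C)=O)[C@@H](c8ccc(OCc9ccccc9)c(OCc9ccccc9)c8)O2
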